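The target in this flask is made quickly and then leaves at a steady pace, and that pace is what I carried through my reckoning.

| flask | substrate | gas phase | remark | time |
|---|---|---|---|---|
| violet | 0.87 M | 200 mM (held) | run made earlier |  |
| grey | 2 M | 200 mM (held) | run made earlier |  |
| flask | 1.3 M | 200 mM (held) |  | 15 d |

| run | time / d | target / % | substrate / % |
|---|---|---|---|
| violet | 0.125 | 19.3 | 50.2 |
| violet | 0.250 | 30.1 | 18.3 |
| violet | 0.500 | 31.1 | 2.0 |
| violet | 1.25 | 8.9 | 0.6 |
| violet | 2.50 | 4.5 | 0 |
| violet | 6.00 | 4.9 | 0 |
| violet | 12.0 | 5.3 | 0 |
| grey | 0.125 | 13.3 | 56.6 |
| grey | 0.250 | 23.8 | 28.9 |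
| grey | 0.500 | 34.2 | 5.8 |
| grey | 1.25 | 26.7 | 0.3 |
| grey | 2.50 | 12.2 | 0.3 |
| grey | 6.00 | 4.8 | 1.2 |
| grey | 12.0 | 4.7 | 0 |

(scatter of a reading: 1 percentage point)

- time up to 15 d at which target stands highest
- the amount of target, in percent of the substrate charged, at that time
- the first time at which target reaches 11%, in the same percent, in d

- amounts and yields of target count crystals too
- given per volume of solution although it is solid: crystals
- at the start none of the gas is dissolved
- candidate steps: gas phase <-> dissolved gas; substrate + dissolved gas -> target; substrate -> side product; target <-> isomer of the product; dissolved gas <-> dormant form; crystals <-> target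

In the first instants of both earlier runs the gas starts to dissolve while the substrate is already going: at 0.125 d the violet run holds 50.2% of its substrate and the grey run 56.6%. By 0.500 d the substrate reads 2.0% in the violet run and 5.8% in the grey run, while the target reads 31.1% and 34.2%. Making is nearly over there, so I expected the high point close to that time.

After that I froze one thing. I took it that while crystals stand, the solution stays at its saturation level of target, so target should turn into isomer at a steady rate in molar per day, a zero-order fall. The readings allow this: the violet run, charged at 0.87 M, loses 0.258 M/d, and the grey run, charged at 2 M, loses 0.220 M/d. Their mean, 0.239 M/d, I call the drain: target lost per litre and day while crystals last. The last readings stand at 5.3% and 4.7%. So I reckoned that the flask, charged at 1.3 M, needs 1.51 d after its peak to fall from the mean peak reading to that late level.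

The forecast put the high point at 33% at 0.45 d and the first crossing of 11% at 0.09 d, and it also read that “target falls at a nearly constant absolute rate”.

The flask gives 35.4% at 0.461 d and first reaches 11% at 0.0790 d, all within the forecast's margins. At the best time, 26.9% of the charge stands as crystals, counted within the target's 35.4%. Those crystals come to 0.350 M, which at the drain last 1.46 d past the best time; the flask still holds 6.95% as crystals at 1.50 d and 0% at 7.50 d.

    gas phase ⇌ dissolved gas, rate k1*(csat - [dissolved gas]) (kL = 0.850 /h)
    substrate + dissolved gas → target (k = 1.70 /M/h)
    substrate → side product (k = 0.120 /h)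
    target ⇌ isomer of the product (K = 11.0, k = 0.150 /h)
    dissolved gas ⇌ dormant form (K = 4.70, k = 0.280 /h)
    crystals ⇌ target, rate k6*(cs6 - [target]) while solid is left; crystals form when [target] > cs6 (solubility = 0.110 M, k = 16.0 /h)

The same flask read at 6.0 d is a second case: the best time plus the reckoned fall at the drain comes to 1.97 d, shorter than 6.0 d, so I expected target to stand near its late level at that reading. The computed flask holds 4.24% target and 0% crystals then.

(The data stem from a simulated flask from invented constants; scatter was added.)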